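## Retrosynthetic overview

1. Kurarinone 30 ⇐ desilylation of tris-silyl flavanone 29; the C2–aryl bond and C2 (S) come from a rhodium-catalysed asymmetric 1,4-addition of ring B arylzinc 27 to chromone 23 (ring B attached last).
2. Chromone 23 (ring C closed onto ring A) ⇐ acetophenone 20 by enaminone formation and acid ring closure.
3. The C8–CH2 bond ⇐ palladium-catalysed Negishi sp3–sp2 coupling of (S)-lavandulylzinc iodide 17 with aryl bromide 7.
4. Bromide 7 ⇐ resorcinol by directed ortho-metalation/bromination, then iridium-catalysed C–H borylation/oxidation and O-methylation (third ring A oxygen).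
5. Lavandulyl unit ⇐ furan-2(5H)-one + isopropenyltrifluoroborate (rhodium-catalysed asymmetric 1,4-addition sets the side-chain stereocentre), then lactol Wittig reaction.

Assumption: "lavandulyl" in names means 5-methyl-2-(prop-1-en-2-yl)hex-4-en-1-yl bound through C1; the same spatial arrangement is (S) in CH2–O, CH2–I and CH2–Zn compounds and (R) once CH2 carries the arene, only because the priority order changes.

## Route

Step 1
Reactants: 1 resorcinol
Product: 2 1,3-bis(methoxymethoxy)benzene
Conditions: NaH, MOMCl, DMF, 0 °C to rt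
Reagents that add atoms: chloromethyl methyl ether, COCCl
Why: Williamson-type double O-alkylation of the phenoxides installs MOM ethers that later act as ortho-directing groups.

Step 2
Reactants: 2 1,3-bis(methoxymethoxy)benzene
Product: 4 2-bromo-1,3-bis(methoxymethoxy)benzene, via 2,6-bis(methoxymethoxy)phenyllithium 3 (not isolated)
Conditions: n-BuLi, THF, 0 °C; then BrCCl2CCl2Br, −78 °C to rt
Reagents that add atoms: n-butyllithium, [Li]CCCC (Li of intermediate 3 only); 1,2-dibromo-1,1,2,2-tetrachloroethane, BrC(Cl)(Cl)C(Cl)(Cl)Br (Br)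
Why: Directed ortho-metalation removes the C2–H flanked by two OMOM groups, and halogen transfer to the aryllithium gives the bromide at that position only.

Step 3
Reactants: 4 2-bromo-1,3-bis(methoxymethoxy)benzene
Product: 6 4-bromo-3,5-bis(methoxymethoxy)phenol, via arylboronic pinacol ester 5 (not isolated)
Conditions: B2pin2, [Ir(OMe)(cod)]2 (1.5 mol%), dtbpy (3 mol%), THF, 70 °C; then aq. NaOH, H2O2, 0 °C
Reagents that add atoms: bis(pinacolato)diboron, CC1(C)OB(OC1(C)C)B1OC(C)(C)C(C)(C)O1 (Bpin of intermediate 5 only); hydrogen peroxide, OO (phenol O)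
Why: Sterically governed iridium-catalysed aromatic C–H borylation occurs only at C5, the one C–H without an ortho substituent, and the boronate is oxidised in the same pot with retention of position.

Step 4
Reactants: 6 4-bromo-3,5-bis(methoxymethoxy)phenol
Product: 7 2-bromo-5-methoxy-1,3-bis(methoxymethoxy)benzene
Conditions: MeI, K2CO3, acetone, 50 °C
Reagents that add atoms: iodomethane, CI
Why: Williamson ether synthesis on the only free phenol fixes the future 5-OMe group.

Step 5
Reactants: 8 furan-2(5H)-one; 9 potassium trifluoro(prop-1-en-2-yl)borate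
Product: 10 (4S)-4-(prop-1-en-2-yl)oxolan-2-one
Conditions: [Rh(cod)2]BF4 (3 mol%), (S)-BINAP (3.3 mol%), toluene–H2O (20:1), 100 °C
Reagents that add atoms: none
Why: Hayashi–Miyaura rhodium-catalysed asymmetric 1,4-addition of an alkenylboron reagent, in which the (S)-BINAP–rhodium alkenyl species adds to one enantioface of the butenolide and sets the lavandulyl stereocentre as 4S (sense by analogy with (S)-3-substituted cyclohexanones from the same ligand; the antipodal ligand is used if the sense is reversed).

Step 6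
Reactants: 10 (4S)-4-(prop-1-en-2-yl)oxolan-2-one
Product: 11 (4S)-4-(prop-1-en-2-yl)oxolan-2-ol (anomer mixture)
Conditions: i-Bu2AlH, CH2Cl2, −78 °C
Reagents that add atoms: none
Why: Partial hydride reduction of a lactone stops at the lactol at low temperature and does not touch the stereocentre.

Step 7
Reactants: 12 2-iodopropane
Product: 13 isopropyltriphenylphosphonium iodide
Conditions: PPh3, toluene, 110 °C
Reagents that add atoms: triphenylphosphine, c1ccc(cc1)P(c1ccccc1)c1ccccc1
Why: SN2 quaternisation of triphenylphosphine gives the Wittig salt.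

Step 8
Reactants: 11 (4S)-4-(prop-1-en-2-yl)oxolan-2-ol; 13 isopropyltriphenylphosphonium iodide
Product: 15 (S)-lavandulol [(2S)-5-methyl-2-(prop-1-en-2-yl)hex-4-en-1-ol], via isopropylidenetriphenylphosphorane 14 (not isolated)
Conditions: n-BuLi, THF, 0 °C; then 11, 0 °C to 50 °C
Reagents that add atoms: none
Why: Wittig olefination of the open hydroxy-aldehyde form of the lactol builds the prenyl terminus, and the stereocentre, being beta to the aldehyde, cannot epimerise.

Step 9
Reactants: 15 (S)-lavandulol
Product: 16 (S)-lavandulyl iodide [(3S)-3-(iodomethyl)-2,6-dimethylhepta-1,5-diene]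
Conditions: I2, PPh3, imidazole, CH2Cl2, 0 °C
Reagents that add atoms: iodine, [I][I]
Why: Appel iodination proceeds by SN2 at the primary carbon and leaves the adjacent stereocentre and both alkenes untouched.

Step 10
Reactants: 16 (S)-lavandulyl iodide; 7 2-bromo-5-methoxy-1,3-bis(methoxymethoxy)benzene
Product: 18 5-methoxy-1,3-bis(methoxymethoxy)-2-[(2R)-lavandulyl]benzene, via (S)-lavandulylzinc iodide 17 (not isolated)
Conditions: Zn, LiCl, THF, 40 °C; then 7, Pd(OAc)2 (2 mol%), CPhos (4 mol%), THF, rt to 45 °C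
Reagents that add atoms: zinc, [Zn] (Zn of intermediate 17 only)
Why: Negishi C(sp3)–C(sp2) coupling in which a bulky biarylphosphine makes reductive elimination from the hindered aryl(alkyl)palladium faster than beta-hydride elimination, so the stereocentre beta to the reacting carbon is carried through unchanged.

Step 11
Reactants: 18 5-methoxy-1,3-bis(methoxymethoxy)-2-[(2R)-lavandulyl]benzene
Product: 20 1-{6-methoxy-2,4-bis(methoxymethoxy)-3-[(2R)-lavandulyl]phenyl}ethan-1-one, via aryllithium 19 (not isolated)
Conditions: n-BuLi, TMEDA, THF, 0 °C; then MeC(O)N(OMe)Me, −78 °C to 0 °C; H2O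
Reagents that add atoms: n-butyllithium, [Li]CCCC (Li of intermediate 19 only); N-methoxy-N-methylacetamide, CC(=O)N(C)OC (acetyl group)
Why: Directed ortho-metalation at either of the two equivalent positions between OMe and OMOM, followed by Weinreb amide acylation that stops at the ketone through the stable chelated adduct.

Step 12
Reactants: 20 1-{6-methoxy-2,4-bis(methoxymethoxy)-3-[(2R)-lavandulyl]phenyl}ethan-1-one
Product: 22 7-hydroxy-5-methoxy-8-[(2R)-lavandulyl]-4H-chromen-4-one, via enaminone 21 (not isolated)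
Conditions: Me2NCH(OMe)2, toluene, 100 °C; then HCl (3 M in MeOH), 40 °C
Reagents that add atoms: N,N-dimethylformamide dimethyl acetal, COC(OC)N(C)C (the CH that becomes C2)
Why: Enaminone condensation followed by acid-mediated MOM methanolysis and intramolecular addition–elimination of the freed ortho-phenol (loss of dimethylamine) closes ring C as the chromone; only one oxygen is ortho to the ketone, so the regiochemistry is fixed.

Step 13
Reactants: 22 7-hydroxy-5-methoxy-8-[(2R)-lavandulyl]-4H-chromen-4-one
Product: 23 7-(tert-butyldimethylsilyloxy)-5-methoxy-8-[(2R)-lavandulyl]-4H-chromen-4-one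
Conditions: TBSCl, imidazole, DMF, rt
Reagents that add atoms: tert-butyldimethylsilyl chloride, CC(C)(C)[Si](C)(C)Cl
Why: Silylation of the acidic 7-OH removes the only protic group before the organozinc step and allows a fluoride endgame.

Step 14
Reactants: 1 resorcinol
Product: 24 1,3-bis(tert-butyldimethylsilyloxy)benzene
Conditions: TBSCl, imidazole, DMF, rt
Reagents that add atoms: tert-butyldimethylsilyl chloride, CC(C)(C)[Si](C)(C)Cl
Why: Standard imidazole-promoted bis-silylation of the phenols.

Step 15
Reactants: 24 1,3-bis(tert-butyldimethylsilyloxy)benzene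
Product: 25 1-bromo-2,4-bis(tert-butyldimethylsilyloxy)benzene
Conditions: NBS, MeCN, 0 °C
Reagents that add atoms: N-bromosuccinimide, O=C1CCC(=O)N1Br
Why: Electrophilic aromatic bromination goes para to one silyloxy group and ortho to the other, because the position between the two silyl ethers is sterically blocked.

Step 16
Reactants: 25 1-bromo-2,4-bis(tert-butyldimethylsilyloxy)benzene; 23 7-(tert-butyldimethylsilyloxy)-5-methoxy-8-[(2R)-lavandulyl]-4H-chromen-4-one
Product: 29 (2S)-2-[2,4-bis(tert-butyldimethylsilyloxy)phenyl]-7-(tert-butyldimethylsilyloxy)-5-methoxy-8-[(2R)-lavandulyl]chroman-4-one, via aryllithium 26 (not isolated), via arylzinc chloride 27 (not isolated), via trimethylsilyl enol ether 28 (not isolated)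
Conditions: 25, n-BuLi, THF, −78 °C; ZnCl2, −78 °C to rt; then 23, [RhCl((S)-binap)]2 (2.5 mol%), TMSCl, THF, 20 °C; then 1 M aq. HCl–THF, 0 °C, 10 min
Reagents that add atoms: n-butyllithium, [Li]CCCC (Li of intermediate 26 only); zinc chloride, Cl[Zn]Cl (ZnCl of intermediate 27 only); chlorotrimethylsilane, C[Si](C)(C)Cl (SiMe3 of intermediate 28 only)
Why: Proposed new method: rhodium/BINAP-catalysed asymmetric 1,4-addition of an ortho-siloxy arylzinc chloride to a chromone with chlorosilane trapping has, to my knowledge, not been shown (closest known reaction type: the same zinc/chlorosilane protocol on 4-quinolones and dihydropyridones, and arylboronic acid additions to chromones in protic media); zinc-to-rhodium transmetalation gives an aryl–rhodium(binap) species that carbometalates C2=C3 on the face set by the (S)-ligand (2S expected, since the (R)-ligand gives (R)-2-aryl-quinolones), and TMSCl silylates the rhodium enolate before it can expel the ring phenoxide, so C2 is locked in 2H-chromene 28 until mild hydrolysis, while the aprotic base-free medium spares the aryl silyl ethers and the protodemetalation-prone nucleophile, and the remote lavandulyl centre is a spectator.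

Step 17
Reactants: 29 (2S)-2-[2,4-bis(tert-butyldimethylsilyloxy)phenyl]-7-(tert-butyldimethylsilyloxy)-5-methoxy-8-[(2R)-lavandulyl]chroman-4-one
Product: 30 kurarinone
Conditions: HF·pyridine, pyridine–THF, 0 °C to rt
Reagents that add atoms: none
Why: Buffered fluoride cleavage of the three aryl silyl ethers avoids both base (retro-oxa-Michael racemisation at C2) and strong acid (cyclisation of the lavandulyl alkene onto the 7-OH), so both stereocentres are delivered intact.

## Compound list

1 | resorcinol | Oc1cccc(O)c1 | starting material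
2 | 1,3-bis(methoxymethoxy)benzene | COCOc1cccc(OCOC)c1 | intermediate
3 | 2,6-bis(methoxymethoxy)phenyllithium | [Li]c1c(OCOC)cccc1OCOC | intermediate
4 | 2-bromo-1,3-bis(methoxymethoxy)benzene | COCOc1cccc(OCOC)c1Br | intermediate
5 | 2-[4-bromo-3,5-bis(methoxymethoxy)phenyl]-4,4,5,5-tetramethyl-1,3,2-dioxaborolane | COCOc1cc(B2OC(C)(C)C(C)(C)O2)cc(OCOC)c1Br | intermediate
6 | 4-bromo-3,5-bis(methoxymethoxy)phenol | COCOc1cc(O)cc(OCOC)c1Br | intermediate
7 | 2-bromo-5-methoxy-1,3-bis(methoxymethoxy)benzene | COCOc1cc(OC)cc(OCOC)c1Br | intermediate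
8 | furan-2(5H)-one | O=C1OCC=C1 | starting material
9 | potassium trifluoro(prop-1-en-2-yl)borate | C=C(C)[B-](F)(F)F.[K+] | starting material
10 | (4S)-4-(prop-1-en-2-yl)oxolan-2-one | C=C(C)[C@H]1COC(=O)C1 | intermediate
11 | (4S)-4-(prop-1-en-2-yl)oxolan-2-ol, anomer mixture | C=C(C)[C@H]1COC(O)C1 | intermediate
12 | 2-iodopropane | CC(C)I | starting material
13 | isopropyltriphenylphosphonium iodide | CC(C)[P+](c1ccccc1)(c1ccccc1)c1ccccc1.[I-] | intermediate
14 | isopropylidenetriphenylphosphorane | CC(C)=P(c1ccccc1)(c1ccccc1)c1ccccc1 | intermediate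
15 | (S)-lavandulol, (2S)-5-methyl-2-(prop-1-en-2-yl)hex-4-en-1-ol | C=C(C)[C@H](CC=C(C)C)CO | intermediate
16 | (S)-lavandulyl iodide, (3S)-3-(iodomethyl)-2,6-dimethylhepta-1,5-diene | C=C(C)[C@H](CC=C(C)C)CI | intermediate
17 | (S)-lavandulylzinc iodide | C=C(C)[C@H](CC=C(C)C)C[Zn]I | intermediate
18 | 5-methoxy-1,3-bis(methoxymethoxy)-2-[(2R)-5-methyl-2-(prop-1-en-2-yl)hex-4-en-1-yl]benzene | C=C(C)[C@H](CC=C(C)C)Cc1c(OCOC)cc(OC)cc1OCOC | intermediate
19 | {6-methoxy-2,4-bis(methoxymethoxy)-3-[(2R)-lavandulyl]phenyl}lithium | C=C(C)[C@H](CC=C(C)C)Cc1c(OCOC)cc(OC)c([Li])c1OCOC | intermediate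
20 | 1-{6-methoxy-2,4-bis(methoxymethoxy)-3-[(2R)-lavandulyl]phenyl}ethan-1-one | C=C(C)[C@H](CC=C(C)C)Cc1c(OCOC)cc(OC)c(C(C)=O)c1OCOC | intermediate
21 | (E)-3-(dimethylamino)-1-{6-methoxy-2,4-bis(methoxymethoxy)-3-[(2R)-lavandulyl]phenyl}prop-2-en-1-one | C=C(C)[C@H](CC=C(C)C)Cc1c(OCOC)cc(OC)c(C(=O)/C=C/N(C)C)c1OCOC | intermediate
22 | 7-hydroxy-5-methoxy-8-[(2R)-lavandulyl]-4H-chromen-4-one | C=C(C)[C@H](CC=C(C)C)Cc1c(O)cc(OC)c2c1OC=CC2=O | intermediate
23 | 7-(tert-butyldimethylsilyloxy)-5-methoxy-8-[(2R)-lavandulyl]-4H-chromen-4-one | C=C(C)[C@H](CC=C(C)C)Cc1c(O[Si](C)(C)C(C)(C)C)cc(OC)c2c1OC=CC2=O | intermediate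
24 | 1,3-bis(tert-butyldimethylsilyloxy)benzene | CC(C)(C)[Si](C)(C)Oc1cccc(O[Si](C)(C)C(C)(C)C)c1 | intermediate
25 | 1-bromo-2,4-bis(tert-butyldimethylsilyloxy)benzene | CC(C)(C)[Si](C)(C)Oc1ccc(Br)c(O[Si](C)(C)C(C)(C)C)c1 | intermediate
26 | [2,4-bis(tert-butyldimethylsilyloxy)phenyl]lithium | CC(C)(C)[Si](C)(C)Oc1ccc([Li])c(O[Si](C)(C)C(C)(C)C)c1 | intermediate
27 | [2,4-bis(tert-butyldimethylsilyloxy)phenyl]zinc chloride | CC(C)(C)[Si](C)(C)Oc1ccc([Zn]Cl)c(O[Si](C)(C)C(C)(C)C)c1 | intermediate
28 | (2S)-2-[2,4-bis(tert-butyldimethylsilyloxy)phenyl]-7-(tert-butyldimethylsilyloxy)-5-methoxy-8-[(2R)-lavandulyl]-4-(trimethylsilyloxy)-2H-chromene | C=C(C)[C@H](CC=C(C)C)Cc1c(O[Si](C)(C)C(C)(C)C)cc(OC)c2c1O[C@H](c1ccc(O[Si](C)(C)C(C)(C)C)cc1O[Si](C)(C)C(C)(C)C)C=C2O[Si](C)(C)C | intermediate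
29 | (2S)-2-[2,4-bis(tert-butyldimethylsilyloxy)phenyl]-7-(tert-butyldimethylsilyloxy)-5-methoxy-8-[(2R)-lavandulyl]chroman-4-one | C=C(C)[C@H](CC=C(C)C)Cc1c(O[Si](C)(C)C(C)(C)C)cc(OC)c2c1O[C@H](c1ccc(O[Si](C)(C)C(C)(C)C)cc1O[Si](C)(C)C(C)(C)C)CC2=O | intermediate
30 | kurarinone, (2S)-2-(2,4-dihydroxyphenyl)-7-hydroxy-5-methoxy-8-[(2R)-5-methyl-2-(prop-1-en-2-yl)hex-4-en-1-yl]chroman-4-one | C=C(C)[C@H](CC=C(C)C)Cc1c(O)cc(OC)c2c1O[C@H](c1ccc(O)cc1O)CC2=O | target

## Step count and weak points

Total steps: 17. Longest linear sequence: 10 (steps 1–4, 10–13, 16, 17; the lavandulyl branch 5, 6, 8, 9 followed by 10–13, 16, 17 is equally long).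

Most likely to fail:

Step 16 (the proposed new arylzinc/chlorosilane addition to a chromone). The hindered ortho-siloxy aryl group may transfer slowly, or the facial selectivity may be lower than on quinolones. The fallback uses the documented boronic acid manifold, which needs water and therefore MOM instead of silyl protection. It sets out from chromone 22 and arene 2 and returns at target 30. Chromone 22 is protected with MOMCl and i-Pr2NEt to give 5-methoxy-7-(methoxymethoxy)-8-[(2R)-lavandulyl]-4H-chromen-4-one F1. Arene 2 is brominated with NBS to 1-bromo-2,4-bis(methoxymethoxy)benzene F2, which by bromine–lithium exchange, B(Oi-Pr)3 and mild hydrolysis gives [2,4-bis(methoxymethoxy)phenyl]boronic acid F3. The known hydroxorhodium-catalysed asymmetric 1,4-addition of an arylboronic acid to a chromone ([Rh(OH)(cod)]2 with an (S)-configured electron-poor biaryl bisphosphine or a chiral diene, toluene–water, 20–50 °C) joins F1 and F3 to the tris-MOM flavanone F4. Methanolysis with dilute HCl in MeOH at room temperature then gives 30.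

Step 10 (Negishi coupling). The bromide is flanked by two alkoxy groups, and the alkylpalladium intermediate carries an allylic beta-hydrogen, so beta-hydride elimination/reinsertion could erode the side-chain stereocentre or give diene. The fallback reverses the polarity and avoids any alkylpalladium species. It sets out from alcohol 15 and bromide 7 and returns at 18. Alcohol 15 is converted with Tf2O and 2,6-lutidine at −78 °C into (S)-lavandulyl trifluoromethanesulfonate F5. Bromide 7 is converted with n-BuLi at −78 °C into [4-methoxy-2,6-bis(methoxymethoxy)phenyl]lithium F6. F6 is alkylated by F5 at −78 to −20 °C (10 mol% CuBr·SMe2 if sluggish) in an SN2 reaction at the primary carbon to give 18.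

Step 5 (asymmetric isopropenyl addition to the butenolide). Five-membered lactones are sluggish acceptors and the ee may be moderate. The fallback replaces asymmetric catalysis by a racemic sequence with enzymatic resolution. It sets out from 8 and returns at 15. Copper-catalysed conjugate addition of CH2=C(CH3)MgBr (CuBr·SMe2, TMSCl, THF, −78 °C) to 8 gives racemic 4-(prop-1-en-2-yl)oxolan-2-one F7. Reduction with i-Bu2AlH gives racemic 4-(prop-1-en-2-yl)oxolan-2-ol F8, and Wittig reaction with ylide 14 gives racemic lavandulol F9. The documented lipase-catalysed transesterification of racemic lavandulol with vinyl acetate, which acylates the (R)-alcohol preferentially, is run past 55% conversion; it removes that enantiomer as (R)-lavandulyl acetate F10 and leaves (S)-lavandulol 15.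

## Further compounds

F1 | step 16 | 5-methoxy-7-(methoxymethoxy)-8-[(2R)-lavandulyl]-4H-chromen-4-one | C=C(C)[C@H](CC=C(C)C)Cc1c(OCOC)cc(OC)c2c1OC=CC2=O
F2 | step 16 | 1-bromo-2,4-bis(methoxymethoxy)benzene | COCOc1ccc(Br)c(OCOC)c1
F3 | step 16 | [2,4-bis(methoxymethoxy)phenyl]boronic acid | COCOc1ccc(B(O)O)c(OCOC)c1
F4 | step 16 | (2S)-2-[2,4-bis(methoxymethoxy)phenyl]-5-methoxy-7-(methoxymethoxy)-8-[(2R)-lavandulyl]chroman-4-one | C=C(C)[C@H](CC=C(C)C)Cc1c(OCOC)cc(OC)c2c1O[C@H](c1ccc(OCOC)cc1OCOC)CC2=O
F5 | step 10 | (S)-lavandulyl trifluoromethanesulfonate | C=C(C)[C@H](CC=C(C)C)COS(=O)(=O)C(F)(F)F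
F6 | step 10 | [4-methoxy-2,6-bis(methoxymethoxy)phenyl]lithium | [Li]c1c(OCOC)cc(OC)cc1OCOC
F7 | step 5 | racemic 4-(prop-1-en-2-yl)oxolan-2-one | C=C(C)C1COC(=O)C1
F8 | step 5 | racemic 4-(prop-1-en-2-yl)oxolan-2-ol | C=C(C)C1COC(O)C1
F9 | step 5 | racemic lavandulol | C=C(C)C(CC=C(C)C)CO
F10 | step 5 | (R)-lavandulyl acetate | C=C(C)[C@@H](CC=C(C)C)COC(C)=O
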